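(The data stem from a simulated flask with constants of no real substance; scatter was added.)

The one constant I need lies in the earlier runs, so the flasks come first.

| flask | left-handed substrate | right-handed substrate | reagent | free catalyst | remark | time |
|---|---|---|---|---|---|---|
| Sunday's | 0.41 M | 0.41 M | 0.55 M | 8.2 mM | run made earlier |  |
| Wednesday's | 0.82 M | 0.82 M | 0.82 M | 8.2 mM | run made earlier |  |
| teal | 0.41 M | 0.41 M | 0.820 M | 8.2 mM |  | 25 h |
| ochre | 0.41 M | 0.41 M | 0.820 M | 2.0 mM |  | 25 h |

| run | time / h | right-handed substrate / % | left-handed substrate / % | left-handed product / % |
|---|---|---|---|---|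
| Sunday's | 1.33 | 39.0 | 30.9 | 18.7 |
| Sunday's | 2.50 | 34.1 | 24.0 | 25.4 |
| Sunday's | 4.00 | 30.1 | 19.8 | 29.6 |
| Sunday's | 5.00 | 27.7 | 19.1 | 31.2 |
| Wednesday's | 0.417 | 46.3 | 42.5 | 6.3 |
| Wednesday's | 1.00 | 44.0 | 35.6 | 14.3 |
| Wednesday's | 2.00 | 40.2 | 29.2 | 20.2 |
| Wednesday's | 5.00 | 33.7 | 23.4 | 25.5 |

(standard deviation of a reading: 0.5 percentage points)

* the winner by excess of right-handed substrate over left-handed substrate among what is left of the two; "neither" if no more than 2 percentage points parts them (teal / ochre / neither)
* excess of right-handed substrate over left-handed substrate among what is left of the two at the end, teal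
* excess of right-handed substrate over left-handed substrate among what is left of the two at the end, ochre

- free catalyst is single-handed; left-handed substrate and right-handed substrate are mirror images of each other, charged as a racemate, each of them at the stated concentration
- the earlier runs were read with a standard deviation of 0.5 percentage points
- an excess is the difference of the two amounts in percent of their sum
- an excess is below zero if the other one leads
- no earlier run changes the charge of free catalyst; that part of a forecast is a guess

I call the left-handed and right-handed substrate together the pair, and I suppose that each pair molecule lost spends one reagent. The pair constant, the rate of loss of the pair divided by pair and reagent at 8.2 mM of free catalyst, comes from integrating that rate for unequal charges. Sunday's last reading gives k = 0.605 L mol⁻¹ h⁻¹, and its first gives 0.661 L mol⁻¹ h⁻¹. Wednesday's run, with twice the pair, gives 0.339 L mol⁻¹ h⁻¹, lower, so I keep Sunday's value, whose pair charge teal shares.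

On that constant I reckon teal to start at 0.407 M h⁻¹. Its reagent matches its pair, so both factors shrink together and the rate falls as the square of the fraction left. In closed form, the rate is the start rate divided by the square of one plus time over τ, with τ = 2.02 h. By 25 h my reckoning slows teal 179-fold and leaves 7.46 % of the pair.

For ochre I guess that the rate follows the catalyst, so τ stretches 4.10-fold to 8.27 h. The slowing is then 16.2-fold, and 24.8 % of the pair stays. Sunday's last reading gives a selectivity factor, the ratio of the logarithms of the fractions left, of 1.63. With that factor held, the excess grows as the pair falls, so I commit to teal, which keeps less in my reckoning.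

The forecast, which differs from me, says 6 % for teal, 28 % for ochre and the winner ochre, judging that “this looks reversible rather than simply running out of reagent”.

The excess of right-handed over left-handed substrate ends at 58.7 % in teal and at 38.0 % in ochre, so teal leads.

    reagent + catalyst intermediate B → free catalyst + right-handed product (k = 40.0 L mol⁻¹ h⁻¹)
    reagent ⇌ dormant form (K = 0.730, k = 0.0380 h⁻¹)
    free catalyst + right-handed substrate ⇌ catalyst intermediate B (K = 7.30 L mol⁻¹, k = 140 L mol⁻¹ h⁻¹)
    reagent + catalyst intermediate A → free catalyst + left-handed product (k = 160 L mol⁻¹ h⁻¹)
    free catalyst + left-handed substrate ⇌ catalyst intermediate A (K = 2.20 L mol⁻¹, k = 1100 L mol⁻¹ h⁻¹)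

The pair left stands near my reckoning: teal holds 6.87 % against 7.46 %, and ochre 27.5 % against 24.8 %. The main reason for the gap between the two excesses is the difference in free catalyst, for ochre's excess with teal's charge of free catalyst stands at 58.7 %. Scaled to a neighbour of ochre with 0.0034 M of free catalyst, the pair constant leaves 16.3 %, and that flask holds 16.9 % of the pair at an excess of 46.6 %.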